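The disconnection cuts C8–C9 and C11–C12. In the target one carbon, C9, spans the seven-membered ring formed by C5, C6, C8, C7, the lactone oxygen, C20 and C10. C8 is flanked by the oxygen-bearing carbons C6 and C7, and C11 carries a hydroxyl, so C8 (as a β-dicarbonyl carbon) and then C11 (as a nitronate) can act as carbanions. In one amine-mediated operation C8 adds to a nitrovinyl group on C10, and the resulting nitronate adds to an enone arm on C8. This closes the cyclopentane (and the bridged δ-lactone) and ring C, and sets C8, C9, C11 and C13. The precursor is a ring A-fused seven-membered β-keto lactone, released in the flask from its β-acetoxy nitro form.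

Key step: step 16

Locants:
- Ring A is C1(OAc), C2, C3, C4(Me2), C5, C10.
- C6 is the cyclopentane carbinol carbon, C7 the lactone C=O and C20 the lactone OCH2.
- Ring C is C8, C9, C11(OH), C12, C13, C14.
- The acrylate is C17H2=C16–C15O2Me.

Assumption: C9 in 11–14, 16–19 and 23–25 forms as a mixture of epimers and is drawn without a descriptor, because it becomes sp2 in 26. C10 in 4 and 5 and C8 in 23–25 are planarised later and are also left open. The C8 descriptor drawn for 26 is arbitrary, since C8 is enolisable.

Remark: C9 is exocyclic to the seven-membered ring, so the first closure is strictly a bridging of that ring rather than a transannular reaction.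

Step 1
Reactants: 1 4,4-dimethylcyclohex-2-en-1-one
Product: 2 4,4-dimethylcyclohexa-2,5-dien-1-one
Conditions: DDQ (1.5 equiv), 1,4-dioxane, reflux
Reagents that add atoms: none
Why: DDQ dehydrogenation of an enone is the standard entry to 4,4-disubstituted cyclohexadienones, the quaternary carbon rules out aromatisation, and the second C=C makes C10 the only enolisable position in steps 3 and 4.

Step 2
Reactants: 2 4,4-dimethylcyclohexa-2,5-dien-1-one
Product: 3 (5R)-5-ethenyl-4,4-dimethylcyclohex-2-en-1-one
Conditions: CH2=CHBF3K (1.2 equiv), [Rh(cod)2]BF4 (3 mol%), (R)-BINAP (3.6 mol%), toluene/H2O, 40 °C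
Reagents that add atoms: potassium vinyltrifluoroborate, C=C[B-](F)(F)F.[K+]
Why: The Hayashi–Miyaura rhodium/BINAP 1,4-addition of an alkenyltrifluoroborate differentiates the two enantiotopic faces of each enone arm and sets C5 (R) by ligand control, with the ligand enantiomer chosen by the usual quadrant model and only a slight excess of borate used to limit a second addition.

Step 3
Reactants: 3 (5R)-5-ethenyl-4,4-dimethylcyclohex-2-en-1-one
Product: 5 C10-(TBS-oxymethyl) enone, via hydroxymethyl enone 4 (not isolated)
Conditions: LDA (1.1 equiv), THF, −78 °C; CH2O (g); TBSOTf (1.3 equiv), −78 → −20 °C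
Reagents that add atoms: formaldehyde, C=O; tert-butyldimethylsilyl triflate, CC(C)(C)[Si](C)(C)OS(=O)(=O)C(F)(F)F
Why: Kinetic α′-deprotonation of the cross-conjugated enone followed by a formaldehyde aldol brings in C20, and silylation of the lithium alkoxide in the same flask forestalls retro-aldol and dehydration, while the C10 configuration is lost again in step 4.

Step 4
Reactants: 5 C10-(TBS-oxymethyl) enone
Product: 6 quaternary enone (CH2OTBS = C20 cis, CH2OH = C9 trans to the C5 ethenyl group)
Conditions: LDA (1.2 equiv), THF, −78 → −40 °C; CH2O (g), −78 °C; AcOH quench at −78 °C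
Reagents that add atoms: formaldehyde, C=O
Why: A second enolate aldol makes C10 quaternary with the electrophile entering anti to the neighbouring C5 ethenyl group, as in the double alkylation of carvone, and the cold acidic quench avoids β-elimination of silanolate and O→O silyl migration.

Step 5
Reactants: 6 quaternary enone
Product: 7 saturated C1 ketone
Conditions: Cu(OAc)2·H2O (5 mol%), 1,2-(Ph2P)2C6H4 (5 mol%), (EtO)2MeSiH, t-BuOH, toluene, rt
Reagents that add atoms: none
Why: Copper hydride conjugate reduction (Stryker/Lipshutz type) saturates only the enone C=C and leaves the isolated ethenyl group, the silyl ether and the ketone.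

Step 6
Reactants: 7 saturated C1 ketone
Product: 8 C1,C9-diol (equatorial C1–OH cis to C20 and to the C5 substituent)
Conditions: NaBH4, MeOH, 0 °C
Reagents that add atoms: none
Why: Borohydride attacks the C1 ketone axially, from the face opposite the axial CH2OTBS group on C10, and gives the equatorial alcohol.

Step 7
Reactants: 8 C1,C9-diol
Product: 9 C9 aldehyde with free C1–OH
Conditions: TEMPO (10 mol%), PhI(OAc)2 (1.1 equiv), CH2Cl2, rt
Reagents that add atoms: none
Why: The oxoammonium (TEMPO/PhI(OAc)2) oxidation takes the primary alcohol to the non-enolisable aldehyde and leaves the hindered secondary C1 alcohol.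

Step 8
Reactants: 9 C9 aldehyde with free C1–OH; 10 nitromethane
Product: 12 nitroaldol acetonide (O1/O9 dioxane), via nitro diol 11 (not isolated)
Conditions: MeNO2 (10 equiv), tetramethylguanidine (10 mol%), THF, 0 °C; then CSA, Me2C(OMe)2, rt
Reagents that add atoms: 2,2-dimethoxypropane, COC(C)(C)OC
Why: The Henry reaction is run now, while neither an acidic β-dicarbonyl carbon nor an enone is present, and the acetonide stores the later nitroalkene as a nitroaldol with a poor leaving group and protects O1 at the same time.

Step 9
Reactants: 12 nitroaldol acetonide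
Product: 14 C6 carboxylic acid, via C6 aldehyde 13 (not isolated)
Conditions: O3, CH2Cl2, −78 °C; Me2S; then NaClO2, NaH2PO4, 2-methylbut-2-ene, t-BuOH/H2O, rt
Reagents that add atoms: ozone, [O-][O+]=O; sodium chlorite, [Na+].[O-]Cl=O
Why: Ozonolysis followed by Pinnick oxidation turns the ethenyl group into the C6 acid under neutral to weakly acidic conditions that spare the nitro group, acetonide and silyl ether and keep the equatorial C5 substituent in place.

Step 10
Reactants: 14 C6 carboxylic acid; 15 Meldrum's acid
Product: 17 acyl Meldrum's acid (enol form), via acid chloride 16 (not isolated)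
Conditions: Me2C=C(Cl)NMe2, CH2Cl2, 0 °C; then 15, DMAP (2.2 equiv), 0 °C → rt
Reagents that add atoms: 1-chloro-N,N,2-trimethylprop-1-en-1-amine, CC(C)=C(Cl)N(C)C (chlorine of 16 only)
Why: Neutral acid chloride formation with Ghosez's reagent and DMAP-mediated C-acylation of Meldrum's acid (Oikawa–Yonemitsu) attach C8 and C7 to the hindered C6 carboxyl without strong base.

Step 11
Reactants: 17 acyl Meldrum's acid
Product: 19 seven-membered β-keto lactone, via hydroxy acyl Meldrum's acid 18 (not isolated)
Conditions: HF·pyridine, pyridine, THF, 0 °C; then slow addition to toluene (2 mM), 110 °C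
Reagents that add atoms: none
Why: Buffered fluoride frees only the primary C20 hydroxyl, and thermolysis (loss of acetone and CO2) gives an acylketene that the cis-disposed hydroxyl traps at high dilution, the known acylketene lactonisation.

Step 12
Reactants: 20 methyl vinyl ketone
Product: 21 3-(hydroxymethyl)but-3-en-2-one
Conditions: aq. CH2O, DABCO (cat.), THF/H2O, rt
Reagents that add atoms: formaldehyde, C=O
Why: This is the Morita–Baylis–Hillman reaction of methyl vinyl ketone with formaldehyde.

Step 13
Reactants: 21 3-(hydroxymethyl)but-3-en-2-one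
Product: 22 3-(bromomethyl)but-3-en-2-one
Conditions: PBr3, Et2O, 0 °C; used fresh
Reagents that add atoms: phosphorus tribromide, BrP(Br)Br
Why: PBr3 converts the primary allylic alcohol into the bromide, and the SN2 and SN2′ pathways give the same product.

Step 14
Reactants: 19 seven-membered β-keto lactone; 22 3-(bromomethyl)but-3-en-2-one
Product: 23 C8-alkylated β-keto lactone with the enone arm
Conditions: NaH (1.0 equiv), THF, 0 °C; 22, −78 → −20 °C
Reagents that add atoms: none
Why: One equivalent of base forms only the β-keto lactone enolate (more acidic than the nitroalkane in aprotic medium and faster to deprotonate), which is C-alkylated by the very reactive 2-acylallyl bromide, and the nitroaldol acetonide survives because it has no good leaving group.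

Step 15
Reactants: 23 C8-alkylated β-keto lactone
Product: 25 C1,C9-bis-acetate (latent precursor), via nitro diol 24 (not isolated)
Conditions: TFA/H2O, CH2Cl2, 0 °C; then Ac2O, Sc(OTf)3 (5 mol%), MeCN, −20 °C
Reagents that add atoms: acetic anhydride, CC(=O)OC(C)=O
Why: Aqueous acid cleaves the acetonide and base-free Lewis acid-catalysed acetylation esterifies both hindered alcohols, which installs the final C1 acetate and turns O9 into a leaving group without starting the elimination.

Step 16
Reactants: 25 C1,C9-bis-acetate
Product: 27 tetracyclic C6 ketone with equatorial C11 nitro and C13 acetyl groups, via nitrovinyl β-keto lactone 26 (not isolated)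
Conditions: i-Pr2NEt (3 equiv), N,N′-bis[3,5-bis(trifluoromethyl)phenyl]thiourea (10 mol%), toluene (5 mM), 0 °C → rt
Reagents that add atoms: none
Why: The amine first expels acetate from C9 by E1cB through the C11 nitronate and so unveils the (E)-nitroalkene 26; it then deprotonates C8, the only carbon between two carbonyl groups, the enolate adds to C9, the C11 nitronate thus formed adds to the enone methylene C12, and the C13 enolate is protonated. The closest known reaction type is the amine/thiourea-catalysed nitro-Michael/Michael domino of 1,3-dicarbonyl compounds with nitroalkenes and enones, here run within one molecule. The first closure is 5-exo-trig (cyclopentane C5–C6–C8–C9–C10, which also completes the bridged δ-lactone) and the second is 6-endo-trig (ring C). C8 is dictated by the bridge, because C9 hangs from C10 and can reach only one face of the ring enolate, leaving C14 as the outward bridgehead substituent; C9 follows from the rotamer in which C9=C11 eclipses the small C10–C20 bond and points away from C5–C6, which places C11 over the lactone bridge. C11 (equatorial nitro) and C13 (equatorial acetyl) remain epimerisable under the amine and settle in the chair of ring C. The step needs ring closure to outrun enolate–enone addition between molecules, secured by high dilution and by the seven-membered ring that keeps C8 next to C9, and it needs C5–H beside the C6 ketone to stay untouched, secured by a base far too weak to enolise a simple ketone.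

Step 17
Reactants: 27 tetracyclic nitro diketone
Product: 28 C16 dioxolane
Conditions: (TMSOCH2)2, TMSOTf (5 mol%), CH2Cl2, −78 → −20 °C
Reagents that add atoms: 1,2-bis(trimethylsilyloxy)ethane, C[Si](C)(C)OCCO[Si](C)(C)C
Why: Noyori ketalisation protects only the unhindered methyl ketone, since the C6 ketone is flanked by quaternary C8 and by C5 next to C4 and is deactivated by the lactone carbonyl, and the low temperature avoids acid-catalysed enolisation at C5.

Step 18
Reactants: 28 C16 dioxolane
Product: 30 C6,C11-diketone, via potassium nitronate 29 (not isolated)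
Conditions: t-BuOK (1.05 equiv), THF, 0 °C; then aq. TiCl3, NH4OAc (pH ≈ 6), THF/H2O, 0 °C → rt
Reagents that add atoms: water, O (oxygen of the C11 ketone); potassium tert-butoxide, CC(C)(C)[O-].[K+] (potassium of 29 only)
Why: McMurry's buffered titanium(III) Nef reaction reduces the nitronate to the imine, which hydrolyses to the C11 ketone near neutrality, conditions that spare the acetate, ketal and β-keto lactone and give C9 little chance to epimerise.

Step 19
Reactants: 30 C6,C11-diketone
Product: 32 C6,C11-diol methyl ketone (C6–OH exo and C11–OH equatorial), via diol ketal 31 (not isolated)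
Conditions: SmI2 (5 equiv), H2O (100 equiv), THF, 0 °C; then 1 M HCl, THF, rt
Reagents that add atoms: water, O (oxygen of the regenerated C16 ketone)
Why: Hydride would reach both ketones from their open faces (exo at C6, away from the lactone at C11) and give the wrong epimers, whereas SmI2–H2O electron transfer/protonation places each oxygen in the less crowded position, equatorial at C11 as in dissolving-metal reduction of 11-oxo steroids and exo at C6, where the endo side is blocked by the axial C4 methyl group and the lactone bridge, and the acid work-up removes the ketal.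

Step 20
Reactants: 32 C6,C11-diol methyl ketone
Product: 33 bis-TMS ether
Conditions: 1-(trimethylsilyl)imidazole, CH2Cl2, rt
Reagents that add atoms: 1-(trimethylsilyl)imidazole, C[Si](C)(C)n1ccnc1
Why: Neutral silylation caps both alcohols without touching the methyl ketone, which matters because a free C6 alkoxide could undergo retro-aldol cleavage in step 21.

Step 21
Reactants: 33 bis-TMS ether
Product: 34 terminal enol triflate (C16–OTf, C16=C17H2)
Conditions: KHMDS (1.05 equiv), THF, −78 °C; Comins' reagent, −78 °C
Reagents that add atoms: N-(5-chloropyridin-2-yl)bis(trifluoromethanesulfonimide), O=S(=O)(N(c1ccc(Cl)cn1)S(=O)(=O)C(F)(F)F)C(F)(F)F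
Why: Kinetic deprotonation of the methyl ketone at its CH3 group by a hindered base and O-triflation give the terminal enol triflate, since the acetate is less acidic and the lactone has no α-hydrogen.

Step 22
Reactants: 34 terminal enol triflate
Product: 36 target CNP0421185.1, via bis-TMS acrylate 35 (not isolated)
Conditions: Pd(OAc)2 (10 mol%), dppf, Et3N, CO (1 atm), MeOH/DMF, 50 °C; then 1 M HCl, 0 °C
Reagents that add atoms: carbon monoxide, [C-]#[O+]; methanol, CO
Why: Palladium-catalysed methoxycarbonylation of the enol triflate (oxidative addition, CO insertion, methanolysis) builds the acrylate C17=C16–C15O2Me, and dilute acid then cleaves the two TMS ethers.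

Compound list

1 | 4,4-dimethylcyclohex-2-en-1-one | CC1(C)CCC(=O)C=C1 | starting material
2 | 4,4-dimethylcyclohexa-2,5-dien-1-one | CC1(C)C=CC(=O)C=C1 | intermediate
3 | (5R)-5-ethenyl-4,4-dimethylcyclohex-2-en-1-one | C=C[C@H]1CC(=O)C=CC1(C)C | intermediate
4 | hydroxymethyl enone (lithium alkoxide in the flask, C10 open) | C=C[C@H]1C(CO)C(=O)C=CC1(C)C | intermediate
5 | C10-(TBS-oxymethyl) enone (C10 open) | C=C[C@H]1C(CO[Si](C)(C)C(C)(C)C)C(=O)C=CC1(C)C | intermediate
6 | quaternary enone, C20 (CH2OTBS) cis and C9 (CH2OH) trans to the ethenyl group | CC(C)(C)[Si](C)(C)OC[C@@]1(CO)C(=O)C=CC(C)(C)[C@H]1C=C | intermediate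
7 | saturated C1 ketone | CC(C)(C)[Si](C)(C)OC[C@@]1(CO)C(=O)CCC(C)(C)[C@H]1C=C | intermediate
8 | C1,C9-diol, C1–OH equatorial | CC(C)(C)[Si](C)(C)OC[C@@]1(CO)[C@@H](O)CCC(C)(C)[C@H]1C=C | intermediate
9 | C9 aldehyde with free C1–OH | CC(C)(C)[Si](C)(C)OC[C@@]1(C=O)[C@@H](O)CCC(C)(C)[C@H]1C=C | intermediate
10 | nitromethane | C[N+](=O)[O-] | starting material
11 | nitro diol (C9 epimers) | CC(C)(C)[Si](C)(C)OC[C@@]1(C(O)C[N+](=O)[O-])[C@@H](O)CCC(C)(C)[C@H]1C=C | intermediate
12 | nitroaldol acetonide | CC(C)(C)[Si](C)(C)OC[C@@]12C(C[N+](=O)[O-])OC(C)(C)O[C@H]1CCC(C)(C)[C@H]2C=C | intermediate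
13 | C6 aldehyde | CC(C)(C)[Si](C)(C)OC[C@@]12C(C[N+](=O)[O-])OC(C)(C)O[C@H]1CCC(C)(C)[C@H]2C=O | intermediate
14 | C6 carboxylic acid | CC(C)(C)[Si](C)(C)OC[C@@]12C(C[N+](=O)[O-])OC(C)(C)O[C@H]1CCC(C)(C)[C@H]2C(=O)O | intermediate
15 | Meldrum's acid | CC1(C)OC(=O)CC(=O)O1 | starting material
16 | acid chloride | CC(C)(C)[Si](C)(C)OC[C@@]12C(C[N+](=O)[O-])OC(C)(C)O[C@H]1CCC(C)(C)[C@H]2C(=O)Cl | intermediate
17 | acyl Meldrum's acid (enol form) | CC(C)(C)[Si](C)(C)OC[C@@]12C(C[N+](=O)[O-])OC(C)(C)O[C@H]1CCC(C)(C)[C@H]2C(O)=C3C(=O)OC(C)(C)OC3=O | intermediate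
18 | hydroxy acyl Meldrum's acid | OC[C@@]12C(C[N+](=O)[O-])OC(C)(C)O[C@H]1CCC(C)(C)[C@H]2C(O)=C3C(=O)OC(C)(C)OC3=O | intermediate
19 | seven-membered β-keto lactone, cis-fused to ring A | O=C1CC(=O)OC[C@@]23C(C[N+](=O)[O-])OC(C)(C)O[C@H]2CCC(C)(C)[C@@H]13 | intermediate
20 | methyl vinyl ketone | CC(=O)C=C | starting material
21 | 3-(hydroxymethyl)but-3-en-2-one | CC(=O)C(=C)CO | intermediate
22 | 3-(bromomethyl)but-3-en-2-one | CC(=O)C(=C)CBr | intermediate
23 | C8-alkylated β-keto lactone (C8 labile) | CC(=O)C(=C)CC1C(=O)OC[C@@]23C(C[N+](=O)[O-])OC(C)(C)O[C@H]2CCC(C)(C)[C@H]3C1=O | intermediate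
24 | nitro diol | CC(=O)C(=C)CC1C(=O)OC[C@@]2(C(O)C[N+](=O)[O-])[C@@H](O)CCC(C)(C)[C@H]2C1=O | intermediate
25 | C1,C9-bis-acetate, latent precursor | CC(=O)C(=C)CC1C(=O)OC[C@@]2(C(OC(C)=O)C[N+](=O)[O-])[C@@H](OC(C)=O)CCC(C)(C)[C@H]2C1=O | intermediate
26 | nitrovinyl β-keto lactone with enone arm, precursor of the key step (one C8 epimer drawn) | CC(=O)C(=C)C[C@H]1C(=O)OC[C@@]2(/C=C/[N+](=O)[O-])[C@@H](OC(C)=O)CCC(C)(C)[C@H]2C1=O | intermediate
27 | tetracyclic C6 ketone with C11 nitro and C13 acetyl | CC(=O)[C@@H]1C[C@H]([N+](=O)[O-])[C@@H]2[C@]3(C1)C(=O)OC[C@]21[C@@H](OC(C)=O)CCC(C)(C)[C@H]1C3=O | intermediate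
28 | C16 dioxolane | CC4(OCCO4)[C@@H]1C[C@H]([N+](=O)[O-])[C@@H]2[C@]3(C1)C(=O)OC[C@]21[C@@H](OC(C)=O)CCC(C)(C)[C@H]1C3=O | intermediate
29 | potassium nitronate | CC4(OCCO4)[C@@H]1CC(=[N+]([O-])[O-])[C@@H]2[C@]3(C1)C(=O)OC[C@]21[C@@H](OC(C)=O)CCC(C)(C)[C@H]1C3=O.[K+] | intermediate
30 | C6,C11-diketone | CC4(OCCO4)[C@@H]1CC(=O)[C@@H]2[C@]3(C1)C(=O)OC[C@]21[C@@H](OC(C)=O)CCC(C)(C)[C@H]1C3=O | intermediate
31 | diol ketal | CC4(OCCO4)[C@@H]1C[C@H](O)[C@@H]2[C@]3(C1)C(=O)OC[C@]21[C@@H](OC(C)=O)CCC(C)(C)[C@H]1[C@@H]3O | intermediate
32 | C6,C11-diol methyl ketone | CC(=O)[C@@H]1C[C@H](O)[C@@H]2[C@]3(C1)C(=O)OC[C@]21[C@@H](OC(C)=O)CCC(C)(C)[C@H]1[C@@H]3O | intermediate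
33 | bis-TMS ether | CC(=O)[C@@H]1C[C@H](O[Si](C)(C)C)[C@@H]2[C@]3(C1)C(=O)OC[C@]21[C@@H](OC(C)=O)CCC(C)(C)[C@H]1[C@@H]3O[Si](C)(C)C | intermediate
34 | terminal enol triflate | C=C(OS(=O)(=O)C(F)(F)F)[C@@H]1C[C@H](O[Si](C)(C)C)[C@@H]2[C@]3(C1)C(=O)OC[C@]21[C@@H](OC(C)=O)CCC(C)(C)[C@H]1[C@@H]3O[Si](C)(C)C | intermediate
35 | bis-TMS acrylate | C=C(C(=O)OC)[C@@H]1C[C@H](O[Si](C)(C)C)[C@@H]2[C@]3(C1)C(=O)OC[C@]21[C@@H](OC(C)=O)CCC(C)(C)[C@H]1[C@@H]3O[Si](C)(C)C | intermediate
36 | CNP0421185.1 | C=C(C(=O)OC)[C@@H]1C[C@H](O)[C@@H]2[C@]3(C1)C(=O)OC[C@]21[C@@H](OC(C)=O)CCC(C)(C)[C@H]1[C@@H]3O | target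

Total step count: 22. Longest linear sequence: 20 steps (steps 1–11 and 14–22).

Steps most likely to fail

1. Step 16.
- What may go wrong: enolate–enone addition between molecules may compete with ring closure. C8 may attack the other nitroalkene rotamer, which inverts C9. The nitronate may be protonated, so that the sequence stalls after the first ring.
- Fallback: the two bond formations are separated. Setting out from 25, Et3N buffered with one equivalent of AcOH in CH2Cl2 at 0 °C should effect elimination and the first Michael addition only, because the nitronate is protonated at once. The bicyclic nitro enone F1 is isolated, and any C9 epimer is removed at this stage. Ring C is then closed as a separate intramolecular nitro-Michael addition with catalytic DBU or TBAF in THF, and the route is rejoined at 27.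

2. Step 19.
- What may go wrong: the ketyl of the 1,4-diketone may cleave the C8–C9 bond reductively, because C8 is a doubly stabilised leaving carbanion while C6 is still a ketone. Proton delivery at C6 may also lack facial control.
- Fallback: the two carbonyl groups are reduced one at a time. Setting out from 30, soft enolisation with TBSOTf/Et3N should convert only the C11 ketone into the C11–C12 silyl enol ether F2. SmI2–H2O then reduces the C6 ketone alone to the C6 exo alcohol F3. HF·pyridine releases the C6-hydroxy C11 ketone F4, in which C8 is only a lactone α-carbon. A second SmI2–H2O reduction gives 31, where the route is rejoined.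

3. Step 11.
- What may go wrong: the freed C20 hydroxyl may attack C6 of the acidic enol (five-ring closure and loss of water) faster than the acylketene forms and is trapped at C7.
- Fallback: C7 is activated at room temperature instead of thermally. Setting out from 14 (through 16 as in step 10), decarboxylative acylation of the magnesium enolate of 3-(tert-butylsulfanyl)-3-oxopropanoic acid (MgCl2, Et3N, MeCN) gives the far less acidic β-keto thioester F5. HF·pyridine gives the hydroxy β-keto thioester F6. Silver(I) trifluoroacetate with Na2HPO4 in dilute THF effects thiophilic activation and lactonisation to 19, where the route is rejoined.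

Further compounds

F1 | step 16 | bicyclic nitro enone (C8–C9 closed, C11H2NO2, enone arm intact) | CC(=O)C(=C)C[C@]12C(=O)OC[C@@]3([C@@H]1C[N+](=O)[O-])[C@@H](OC(C)=O)CCC(C)(C)[C@H]3C2=O
F2 | step 19 | C11–C12 silyl enol ether | CC4(OCCO4)[C@@H]1C=C(O[Si](C)(C)C(C)(C)C)[C@@H]2[C@]3(C1)C(=O)OC[C@]21[C@@H](OC(C)=O)CCC(C)(C)[C@H]1C3=O
F3 | step 19 | C6 exo alcohol (silyl enol ether retained) | CC4(OCCO4)[C@@H]1C=C(O[Si](C)(C)C(C)(C)C)[C@@H]2[C@]3(C1)C(=O)OC[C@]21[C@@H](OC(C)=O)CCC(C)(C)[C@H]1[C@@H]3O
F4 | step 19 | C6-hydroxy C11 ketone | CC4(OCCO4)[C@@H]1CC(=O)[C@@H]2[C@]3(C1)C(=O)OC[C@]21[C@@H](OC(C)=O)CCC(C)(C)[C@H]1[C@@H]3O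
F5 | step 11 | β-keto thioester | CC(C)(C)[Si](C)(C)OC[C@@]12C(C[N+](=O)[O-])OC(C)(C)O[C@H]1CCC(C)(C)[C@H]2C(=O)CC(=O)SC(C)(C)C
F6 | step 11 | hydroxy β-keto thioester | OC[C@@]12C(C[N+](=O)[O-])OC(C)(C)O[C@H]1CCC(C)(C)[C@H]2C(=O)CC(=O)SC(C)(C)C
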